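**Plan**
- Retrosynthesis: the ring B phenol is unmasked last. The pyran ring is cut at O1–C2 (oxa-6π closure of an ortho-quinone methide) and at C3–C4 (alkenyl Grignard on a C4 aldehyde). The O–CH2 bond of the C7 prenyl ether is cut next.
- Enabling feature: ring A (C4a, C5, C6, C7, C8, C8a) carries oxygen on C7 and C8a, the arylethyl chain on C5 and the one-carbon unit C4 on C4a. This is the pattern of a 6-alkyl-2,4-dihydroxybenzoic acid, that is, a folded tetraketide, so C4a–C5 can be cut back to an open diketo-dioxinone.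
- The open chain is cut at C5–C6 (dianion plus Weinreb amide) and at C7–C8 (dioxinone dienolate plus acetyl chloride).
- Forward: C7–C8 and then C5–C6 join the chain. Ring A closes by aldol aromatisation (C4a–C5), the C7 oxygen is prenylated, and the pyran ring closes last. Ring B arrives intact with phloretic acid.
- Stereochemistry: the target has no stereocentre, and C3=C4 is cis because it lies in the ring. The transient centres of 12 and 18 are destroyed in the flask.

Key step: step 5

Assumption: LiN(SiMe3)2, LiN(i-Pr)2, i-Bu2AlH and (2-methylprop-1-enyl)magnesium bromide are used as purchased solutions. Atom labels C2 to C8a follow the chromene numbering of the target, which coincides with the benzodioxinone numbering for C4 to C8a.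

**Step 1**
Reactants: 1 2,2,6-trimethyl-4H-1,3-dioxin-4-one; 2 acetyl chloride
Product: 4 2,2-dimethyl-6-(2-oxopropyl)-4H-1,3-dioxin-4-one, via lithium dienolate 3 (not isolated)
Conditions: 1 (2 equiv), LiN(SiMe3)2 (2 equiv), THF, −78 °C, 1 h; 2 (1 equiv), −78 to −20 °C; 1 M HCl
Reagents that add atoms: acetyl chloride (2), CC(=O)Cl; LiN(SiMe3)2, [Li]N([Si](C)(C)C)[Si](C)(C)C (lithium of 3 only)
Why: Kinetic deprotonation of the C6 methyl group gives the cross-conjugated dienolate 3, which acid chlorides acylate at the gamma carbon (vinylogous Claisen-type C-acylation, forming C7–C8), and the second equivalent of 3 absorbs the acidic proton of 4 so that double acylation is suppressed.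

**Step 2**
Reactants: 5 3-(4-hydroxyphenyl)propanoic acid (phloretic acid)
Product: 7 3-[4-(tert-butyldimethylsilyloxy)phenyl]propanoic acid, via bis-silylated ester 6 (not isolated)
Conditions: TBSCl (2.3 equiv), imidazole (5 equiv), DMF, rt; then K2CO3 (1 equiv), THF–MeOH–H2O, rt, 1 h; 1 M HCl to pH 4, 0 °C
Reagents that add atoms: tert-butyldimethylsilyl chloride, CC(C)(C)[Si](C)(C)Cl
Why: Exhaustive silylation followed by selective solvolysis is the standard protection of phenolic acids, because a silyl ester is cleaved by dilute carbonate far faster than an aryl silyl ether.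

**Step 3**
Reactants: 7 3-[4-(tert-butyldimethylsilyloxy)phenyl]propanoic acid
Product: 9 3-[4-(tert-butyldimethylsilyloxy)phenyl]-N-methoxy-N-methylpropanamide, via acyl imidazole 8 (not isolated)
Conditions: 1,1'-carbonyldiimidazole (1.1 equiv), CH2Cl2, rt, 1 h; MeNH(OMe)·HCl (1.3 equiv), rt
Reagents that add atoms: N,O-dimethylhydroxylamine hydrochloride, CNOC.Cl; 1,1'-carbonyldiimidazole, O=C(n1ccnc1)n1ccnc1 (imidazolyl group of 8 only)
Why: Carbonyldiimidazole activation and aminolysis of the acyl imidazole is the routine Weinreb amide synthesis, and its near-neutral medium leaves the aryl silyl ether untouched.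

**Step 4**
Reactants: 4 2,2-dimethyl-6-(2-oxopropyl)-4H-1,3-dioxin-4-one; 9 3-[4-(tert-butyldimethylsilyloxy)phenyl]-N-methoxy-N-methylpropanamide
Product: 11 6-{6-[4-(tert-butyldimethylsilyloxy)phenyl]-2,4-dioxohexyl}-2,2-dimethyl-4H-1,3-dioxin-4-one, via dilithium dianion 10 (not isolated)
Conditions: 4 (1.5 equiv), LiN(i-Pr)2 (3.1 equiv), THF, −78 °C, 1 h; 9 (1 equiv), −78 to −30 °C; cold 1 M HCl to pH 3
Reagents that add atoms: LiN(i-Pr)2, [Li]N(C(C)C)C(C)C (lithium of 10 only)
Why: Double deprotonation gives a beta-dicarbonyl-type dianion that reacts at its last-formed terminal carbon (crossed Claisen acylation, forming C5–C6), and the Weinreb amide holds the adduct as a chelated tetrahedral intermediate until the quench, so neither over-addition nor proton exchange with the more acidic product consumes 10.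

**Step 5**
Reactants: 11 6-{6-[4-(tert-butyldimethylsilyloxy)phenyl]-2,4-dioxohexyl}-2,2-dimethyl-4H-1,3-dioxin-4-one
Product: 13 5-{2-[4-(tert-butyldimethylsilyloxy)phenyl]ethyl}-7-hydroxy-2,2-dimethyl-4H-1,3-benzodioxin-4-one, via cyclic aldol 12 (not isolated)
Conditions: Et3N (5 equiv), CH2Cl2, rt, 16 h
Reagents that add atoms: none
Why: Et3N reversibly deprotonates the CH2 between the dioxinone and the first ketone, which turns the heterocycle into its vinylogous enolate, and the alpha carbon of that enolate (dioxinone C5, future C4a) adds to the remote ketone carbon next to the arylethyl group (future C5) to give aldol 12; E1cB loss of water and enolisation of the remaining ring ketone (future C7) then make the process irreversible by aromatisation. The closest known reaction type is the polyketide-like aldol aromatisation of 3,5,7-triketo acid derivatives, which is established for diketo-dioxinones with amine or carbonate bases. Ring A closes in a favoured 6-(enolexo)-exo-trig mode, the only carbocycle larger than four atoms that the 1,3-spacing of the carbonyl groups allows by aldol addition. No stereocentre is created in 13, since the two transient centres of 12 are erased on dehydration. The selectivity needed is C–C closure in preference to O-cyclisation to a pyranone or Claisen closure onto the carboxyl carbon C4, and it is secured because the acetonide ties up both the carboxyl group and the C8a oxygen, leaves C4 a poor electrophile, and at room temperature stays far below the temperature at which dioxinones fragment to acylketenes. The C7 hydroxyl is thereby formed free while the C8a oxygen stays masked, which makes the next alkylation regiospecific.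

**Step 6**
Reactants: 13 5-{2-[4-(tert-butyldimethylsilyloxy)phenyl]ethyl}-7-hydroxy-2,2-dimethyl-4H-1,3-benzodioxin-4-one; 14 prenyl bromide (1-bromo-3-methylbut-2-ene)
Product: 15 5-{2-[4-(tert-butyldimethylsilyloxy)phenyl]ethyl}-2,2-dimethyl-7-(3-methylbut-2-enyloxy)-4H-1,3-benzodioxin-4-one
Conditions: 14 (1.2 equiv), K2CO3 (1.5 equiv), dry acetone, rt
Reagents that add atoms: prenyl bromide (14), CC(C)=CCBr
Why: In this Williamson ether synthesis the C7 phenol is the only free hydroxyl and, being para to the ester carbonyl, is acidic enough for K2CO3 at room temperature, so SN2 O-alkylation by the primary allylic bromide is fast while the aryl silyl ether persists in the dry medium.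

**Step 7**
Reactants: 15 5-{2-[4-(tert-butyldimethylsilyloxy)phenyl]ethyl}-2,2-dimethyl-7-(3-methylbut-2-enyloxy)-4H-1,3-benzodioxin-4-one
Product: 16 2-{2-[4-(tert-butyldimethylsilyloxy)phenyl]ethyl}-6-hydroxy-4-(3-methylbut-2-enyloxy)benzaldehyde
Conditions: i-Bu2AlH (1.5 equiv), CH2Cl2, −78 °C, 1 h; aq. potassium sodium tartrate, rt
Reagents that add atoms: none
Why: Partial hydride reduction of 2,2-dimethyl-1,3-benzodioxin-4-ones is a known entry to salicylaldehydes, because the aluminium hemiacetal is stable at −78 °C and collapses on hydrolysis with loss of acetone, releasing the C4 aldehyde and the C8a phenol together.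

**Step 8**
Reactants: 16 2-{2-[4-(tert-butyldimethylsilyloxy)phenyl]ethyl}-6-hydroxy-4-(3-methylbut-2-enyloxy)benzaldehyde; 17 (2-methylprop-1-enyl)magnesium bromide
Product: 20 tert-butyl(dimethyl){4-[2-(2,2-dimethyl-7-(3-methylbut-2-enyloxy)-2H-chromen-5-yl)ethyl]phenoxy}silane, via allylic carbinol 18 (not isolated), via ortho-quinone methide 19 (not isolated)
Conditions: 17 (3 equiv), THF, 0 °C to rt; aq. NH4Cl; crude 18, pyridinium p-toluenesulfonate (0.1 equiv), toluene, 70 °C
Reagents that add atoms: (2-methylprop-1-enyl)magnesium bromide (17), CC(C)=C[Mg]Br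
Why: Grignard 1,2-addition (the first equivalent is spent on the phenol) forms C3–C4 and gives the racemic, doubly donor-activated allylic carbinol 18; this loses water on gentle acid-assisted warming to quinone methide 19, whose alkenyl arm is pushed towards the carbonyl oxygen by the C5 chain, and oxa-6π electrocyclisation then forms O1–C2, the established salicylaldehyde-to-2H-chromene sequence in which the carbinol centre disappears.

**Step 9**
Reactants: 20 tert-butyl(dimethyl){4-[2-(2,2-dimethyl-7-(3-methylbut-2-enyloxy)-2H-chromen-5-yl)ethyl]phenoxy}silane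
Product: 21 4-{2-[2,2-dimethyl-7-(3-methylbut-2-enyloxy)-2H-chromen-5-yl]ethyl}phenol (CNP0337021.0)
Conditions: Bu4NF (1.1 equiv), AcOH (1.1 equiv), THF, 0 °C
Reagents that add atoms: none
Why: Fluoride-induced desilylation of an aryl silyl ether is fast at 0 °C because a strong Si–F bond forms and a phenoxide leaves, and the acetic acid buffer keeps the medium near neutral, to which the prenyl ether and the chromene are inert.

**Compound list**
1 | 2,2,6-trimethyl-4H-1,3-dioxin-4-one | CC1=CC(=O)OC(C)(C)O1 | starting material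
2 | acetyl chloride | CC(=O)Cl | starting material
3 | lithium 2,2-dimethyl-6-methylidene-6H-1,3-dioxin-4-olate (dienolate of 1) | C=C1C=C(O[Li])OC(C)(C)O1 | intermediate
4 | 2,2-dimethyl-6-(2-oxopropyl)-4H-1,3-dioxin-4-one | CC(=O)CC1=CC(=O)OC(C)(C)O1 | intermediate
5 | 3-(4-hydroxyphenyl)propanoic acid (phloretic acid) | O=C(O)CCc1ccc(O)cc1 | starting material
6 | tert-butyldimethylsilyl 3-[4-(tert-butyldimethylsilyloxy)phenyl]propanoate | CC(C)(C)[Si](C)(C)OC(=O)CCc1ccc(O[Si](C)(C)C(C)(C)C)cc1 | intermediate
7 | 3-[4-(tert-butyldimethylsilyloxy)phenyl]propanoic acid | O=C(O)CCc1ccc(O[Si](C)(C)C(C)(C)C)cc1 | intermediate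
8 | 3-[4-(tert-butyldimethylsilyloxy)phenyl]-1-(1H-imidazol-1-yl)propan-1-one | O=C(CCc1ccc(O[Si](C)(C)C(C)(C)C)cc1)n1ccnc1 | intermediate
9 | 3-[4-(tert-butyldimethylsilyloxy)phenyl]-N-methoxy-N-methylpropanamide | CON(C)C(=O)CCc1ccc(O[Si](C)(C)C(C)(C)C)cc1 | intermediate
10 | dilithium dianion of 4 (bis-enolate: OLi on dioxinone C4, CH=C(OLi)=CH2 arm on C6) | C=C(O[Li])C=C1C=C(O[Li])OC(C)(C)O1 | intermediate
11 | 6-{6-[4-(tert-butyldimethylsilyloxy)phenyl]-2,4-dioxohexyl}-2,2-dimethyl-4H-1,3-dioxin-4-one | CC1(C)OC(=O)C=C(CC(=O)CC(=O)CCc2ccc(O[Si](C)(C)C(C)(C)C)cc2)O1 | intermediate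
12 | 5-{2-[4-(tert-butyldimethylsilyloxy)phenyl]ethyl}-5-hydroxy-2,2-dimethyl-4a,5-dihydro-4H-1,3-benzodioxine-4,7(6H)-dione (racemic, both diastereomers) | CC1(C)OC(=O)C2C(O1)=CC(=O)CC2(O)CCc3ccc(O[Si](C)(C)C(C)(C)C)cc3 | intermediate
13 | 5-{2-[4-(tert-butyldimethylsilyloxy)phenyl]ethyl}-7-hydroxy-2,2-dimethyl-4H-1,3-benzodioxin-4-one | CC1(C)OC(=O)c2c(CCc3ccc(O[Si](C)(C)C(C)(C)C)cc3)cc(O)cc2O1 | intermediate
14 | prenyl bromide (1-bromo-3-methylbut-2-ene) | CC(C)=CCBr | starting material
15 | 5-{2-[4-(tert-butyldimethylsilyloxy)phenyl]ethyl}-2,2-dimethyl-7-(3-methylbut-2-enyloxy)-4H-1,3-benzodioxin-4-one | CC(C)=CCOc1cc(CCc2ccc(O[Si](C)(C)C(C)(C)C)cc2)c2c(c1)OC(C)(C)OC2=O | intermediate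
16 | 2-{2-[4-(tert-butyldimethylsilyloxy)phenyl]ethyl}-6-hydroxy-4-(3-methylbut-2-enyloxy)benzaldehyde | CC(C)=CCOc1cc(O)c(C=O)c(CCc2ccc(O[Si](C)(C)C(C)(C)C)cc2)c1 | intermediate
17 | (2-methylprop-1-enyl)magnesium bromide | CC(C)=C[Mg]Br | starting material
18 | rac-3-{2-[4-(tert-butyldimethylsilyloxy)phenyl]ethyl}-2-(1-hydroxy-3-methylbut-2-enyl)-5-(3-methylbut-2-enyloxy)phenol | CC(C)=CCOc1cc(O)c(C(O)C=C(C)C)c(CCc2ccc(O[Si](C)(C)C(C)(C)C)cc2)c1 | intermediate
19 | (6Z)-5-{2-[4-(tert-butyldimethylsilyloxy)phenyl]ethyl}-6-(3-methylbut-2-enylidene)-3-(3-methylbut-2-enyloxy)cyclohexa-2,4-dien-1-one | CC(C)=CCOC1=CC(=O)/C(=C\C=C(C)C)C(CCc2ccc(O[Si](C)(C)C(C)(C)C)cc2)=C1 | intermediate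
20 | tert-butyl(dimethyl){4-[2-(2,2-dimethyl-7-(3-methylbut-2-enyloxy)-2H-chromen-5-yl)ethyl]phenoxy}silane | CC(C)=CCOc1cc(CCc2ccc(O[Si](C)(C)C(C)(C)C)cc2)c2c(c1)OC(C)(C)C=C2 | intermediate
21 | 4-{2-[2,2-dimethyl-7-(3-methylbut-2-enyloxy)-2H-chromen-5-yl]ethyl}phenol | CC(C)=CCOc1cc(CCc2ccc(O)cc2)c2c(c1)OC(C)(C)C=C2 | target

**Step count**
Total step count: 9.
Longest linear sequence: 8 steps (5 to 21 through steps 2 to 9). Step 1 is the short convergent branch.

**Steps most likely to fail**

Step 4.
- Risk: proton transfer between the dianion and the enolisable amide, O-acylation, and decay or premature cyclisation of the sensitive tricarbonyl chain during work-up may all erode conversion.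
- The fallback sets out from 1 and 7 and comes back at 11. It replaces the strong-base dianion by soft enolisation.
- Allyl hydrogen malonate is treated with oxalyl chloride (cat. DMF) to give allyl 3-chloro-3-oxopropanoate F1.
- F1 acylates dienolate 3 (from 1 and LiN(SiMe3)2) to give allyl 4-(2,2-dimethyl-4-oxo-4H-1,3-dioxin-6-yl)-3-oxobutanoate F2.
- Acid 7 is converted with oxalyl chloride into 3-[4-(tert-butyldimethylsilyloxy)phenyl]propanoyl chloride F3.
- MgCl2 and pyridine in CH2Cl2 at 0 °C join F2 and F3 by C-acylation at the carbon between ester and ketone. This gives allyl 2-{3-[4-(tert-butyldimethylsilyloxy)phenyl]propanoyl}-4-(2,2-dimethyl-4-oxo-4H-1,3-dioxin-6-yl)-3-oxobutanoate F4.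
- The zerovalent palladium catalyst Pd(PPh3)4 with morpholine in THF then removes the allyl group. The freed beta-keto acid decarboxylates to 11.

Step 8.
- Risk: addition to the aldehyde may be sluggish, because it is flanked on both sides and deactivated as its magnesium phenoxide. The quinone methide may also be diverted by dimerisation or by a hydrogen shift to a dienyl phenol.
- The fallback sets out from 16 and comes back at 20. It fixes the cis C3=C4 geometry in a lactone before C2 is built.
- (Triphenylphosphoranylidene)ketene in toluene at 80 °C acylates the phenol, and the ester ylide closes by intramolecular Wittig olefination. The product is 5-{2-[4-(tert-butyldimethylsilyloxy)phenyl]ethyl}-7-(3-methylbut-2-enyloxy)-2H-chromen-2-one F5.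
- Excess MeMgBr in THF at 0 °C adds twice to the lactone carbonyl. This gives 3-{2-[4-(tert-butyldimethylsilyloxy)phenyl]ethyl}-2-[(Z)-3-hydroxy-3-methylbut-1-enyl]-5-(3-methylbut-2-enyloxy)phenol F6.
- Catalytic pyridinium p-toluenesulfonate in CH2Cl2 closes O1–C2 by ionisation of the tertiary allylic alcohol and capture by the neighbouring phenol, giving 20.

Step 7.
- Risk: over-reduction if the aluminium hemiacetal collapses before the quench, or incomplete reduction of the hindered carbonyl. Either would leave mixtures of oxidation levels.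
- The fallback sets out from 15 and comes back at 16. It abandons the partial reduction for a full reduction and re-oxidation.
- Excess i-Bu2AlH in CH2Cl2 at 0 °C drives the reduction through to 3-{2-[4-(tert-butyldimethylsilyloxy)phenyl]ethyl}-2-(hydroxymethyl)-5-(3-methylbut-2-enyloxy)phenol F7.
- MnO2 in CH2Cl2 at rt then oxidises the benzylic alcohol selectively to 16.

**Further compounds**
F1 | step 4 | allyl 3-chloro-3-oxopropanoate | C=CCOC(=O)CC(=O)Cl
F2 | step 4 | allyl 4-(2,2-dimethyl-4-oxo-4H-1,3-dioxin-6-yl)-3-oxobutanoate | C=CCOC(=O)CC(=O)CC1=CC(=O)OC(C)(C)O1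
F3 | step 4 | 3-[4-(tert-butyldimethylsilyloxy)phenyl]propanoyl chloride | O=C(Cl)CCc1ccc(O[Si](C)(C)C(C)(C)C)cc1
F4 | step 4 | allyl 2-{3-[4-(tert-butyldimethylsilyloxy)phenyl]propanoyl}-4-(2,2-dimethyl-4-oxo-4H-1,3-dioxin-6-yl)-3-oxobutanoate (racemic, largely enolised) | C=CCOC(=O)C(C(=O)CCc1ccc(O[Si](C)(C)C(C)(C)C)cc1)C(=O)CC1=CC(=O)OC(C)(C)O1
F5 | step 8 | 5-{2-[4-(tert-butyldimethylsilyloxy)phenyl]ethyl}-7-(3-methylbut-2-enyloxy)-2H-chromen-2-one | CC(C)=CCOc1cc(CCc2ccc(O[Si](C)(C)C(C)(C)C)cc2)c2c(c1)OC(=O)C=C2
F6 | step 8 | 3-{2-[4-(tert-butyldimethylsilyloxy)phenyl]ethyl}-2-[(Z)-3-hydroxy-3-methylbut-1-enyl]-5-(3-methylbut-2-enyloxy)phenol | CC(C)=CCOc1cc(O)c(/C=C\C(C)(C)O)c(CCc2ccc(O[Si](C)(C)C(C)(C)C)cc2)c1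
F7 | step 7 | 3-{2-[4-(tert-butyldimethylsilyloxy)phenyl]ethyl}-2-(hydroxymethyl)-5-(3-methylbut-2-enyloxy)phenol | CC(C)=CCOc1cc(O)c(CO)c(CCc2ccc(O[Si](C)(C)C(C)(C)C)cc2)c1
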